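**Plan**
- Retrosynthetic cuts, in order: the MOM acetal on O8 and the C3–OH bond (back to C3–Br); then both ring bonds of C3 (C2–C3 and C3–C4) at once; then the aryl–acyl bond C4–C4a and the ether bond O1–C2.
- The double cut at C3 is possible because ring C (O1, C2, C3, C4, C4a, C8a) is the furan ring of a 2-aryl-3-oxybenzofuran (O1, C2, C4, C4a, C8a) with one extra atom, C3, set between C2 and the carbonyl carbon C4.
- Forward: ring A is completed first from 2,3,4-trimethoxybenzaldehyde (Dakin oxidation, MOM-directed lithiation/oxidation, iodination). The furan ring is then closed by O-alkylation and Parham acylation and trapped as its silyl enol ether.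
- Dibromocarbene expands the furan to the pyranone and leaves bromine on C3; C–Br is converted to C–OH and the MOM group is removed last.
- Stereochemistry: the target has no stereocentre; stereocentres in intermediates are racemic and are erased.

Key step: step 8

Remark: the target is achiral, so the compound itself is the required single stereoisomer. The racemic intermediates (the α-bromo ester, the aryloxy ester and its aryllithium, the cyclopropane adduct) are drawn without stereodescriptors.

**Route**

Step 1
Reactants: 1 2,3,4-trimethoxybenzaldehyde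
Product: 3 2,3,4-trimethoxyphenol, via 2,3,4-trimethoxyphenyl formate 2 (not isolated)
Conditions: 30% H2O2, H2SO4 (cat.), MeOH, rt
Reagents that add atoms: hydrogen peroxide, OO
Why: Acid-catalysed Dakin (Baeyer–Villiger-type) oxidation, in which the electron-rich aryl group migrates to oxygen and the aryl formate is methanolysed in the same flask.

Step 2
Reactants: 3 2,3,4-trimethoxyphenol
Product: 4 1,2,3-trimethoxy-4-(methoxymethoxy)benzene
Conditions: MOMCl, iPr2NEt, CH2Cl2, 0 °C → rt
Reagents that add atoms: chloromethyl methyl ether, COCCl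
Why: Williamson-type O-alkylation (MOM protection); the MOM ether directs the next lithiation, tolerates all basic and organometallic steps and leaves in dilute acid at the end.

Step 3
Reactants: 4 1,2,3-trimethoxy-4-(methoxymethoxy)benzene
Product: 7 3,4,5-trimethoxy-2-(methoxymethoxy)phenol, via ortho-aryllithium 5 (not isolated), via dimethyl arylboronate 6 (not isolated)
Conditions: n-BuLi, TMEDA, THF, −20 → 0 °C; B(OMe)3, −78 °C → rt; AcOH, 30% H2O2, 0 °C → rt
Reagents that add atoms: hydrogen peroxide, OO (the new oxygen); n-butyllithium, [Li]CCCC (lithium of 5 only); trimethyl borate, COB(OC)OC (boron group of 6 only)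
Why: Directed ortho-metalation, in which the chelating OMOM group outranks OMe and sends lithium to the CH next to it, followed by borylation and peroxide oxidation of the arylboronate (C-to-O shift) to give the phenol.

Step 4
Reactants: 7 3,4,5-trimethoxy-2-(methoxymethoxy)phenol
Product: 8 2-iodo-3,4,5-trimethoxy-6-(methoxymethoxy)phenol
Conditions: NIS, CH2Cl2, −20 → 0 °C, dark
Reagents that add atoms: N-iodosuccinimide, O=C1CCC(=O)N1I
Why: Electrophilic aromatic iodination at the only remaining ring CH, which is ortho to the free hydroxyl; the neutral reagent at low temperature should spare the MOM acetal and limit oxidation of the electron-rich phenol.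

Step 5
Reactants: 9 methyl (4-methoxyphenyl)acetate
Product: 10 methyl bromo(4-methoxyphenyl)acetate (racemic)
Conditions: NBS, AIBN (cat.), PhCF3, 80 °C
Reagents that add atoms: N-bromosuccinimide, O=C1CCC(=O)N1Br
Why: Wohl–Ziegler radical bromination at the benzylic CH2, whose radical is stabilised by both the aryl ring and the ester.

Step 6
Reactants: 8 2-iodo-3,4,5-trimethoxy-6-(methoxymethoxy)phenol; 10 methyl bromo(4-methoxyphenyl)acetate
Product: 11 methyl [2-iodo-3,4,5-trimethoxy-6-(methoxymethoxy)phenoxy](4-methoxyphenyl)acetate (racemic)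
Conditions: K2CO3, DMF, rt
Reagents that add atoms: none
Why: Williamson ether synthesis (SN2 of the phenoxide on an activated benzylic α-bromo ester) forming the future O1–C2 bond; C-alkylation is excluded because the ring is fully substituted.

Step 7
Reactants: 11 methyl [2-iodo-3,4,5-trimethoxy-6-(methoxymethoxy)phenoxy](4-methoxyphenyl)acetate
Product: 14 tert-butyl{[4,5,6-trimethoxy-7-(methoxymethoxy)-2-(4-methoxyphenyl)-1-benzofuran-3-yl]oxy}dimethylsilane, via aryllithium 12 (not isolated), via lithium benzofuran-3-olate 13 (not isolated)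
Conditions: t-BuLi (2.1 equiv), THF, −100 → −40 °C; TBSCl, DMPU, −40 °C → rt
Reagents that add atoms: tert-butyldimethylsilyl chloride, CC(C)(C)[Si](C)(C)Cl; tert-butyllithium, [Li]C(C)(C)C (lithium of 12 and 13 only)
Why: Parham cyclisation, in which iodine–lithium exchange at −100 °C should outrun deprotonation of the α-C–H and attack on the ester, the aryllithium acylates itself on the methyl ester (5-exo-trig, new C3–C3a bond), the expelled methoxide enolises the ketone to the aromatic benzofuran-3-olate, and O-silylation in the same flask avoids handling the autoxidation-prone 2-arylbenzofuran-3(2H)-one.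

Step 8
Reactants: 14 tert-butyl{[4,5,6-trimethoxy-7-(methoxymethoxy)-2-(4-methoxyphenyl)-1-benzofuran-3-yl]oxy}dimethylsilane; 15 bromoform
Product: 18 3-bromo-5,6,7-trimethoxy-8-(methoxymethoxy)-2-(4-methoxyphenyl)-4H-chromen-4-one, via dibromocyclopropane adduct 16 (not isolated), via 4-siloxybenzopyrylium bromide 17 (not isolated)
Conditions: CHBr3, KOtBu, hexane–toluene, −30 °C → rt
Reagents that add atoms: bromoform (15), BrC(Br)Br
Why: Proposed new method: tribromomethanide from 15 and KOtBu loses bromide to give dibromocarbene, which adds as an electrophile across the furan C2=C3 bond of 14 ([2+1] cheletropic addition to the O1–C2=C3–OSi enol ether) to give the fused gem-dibromocyclopropane 16; loss of the endo bromide is concerted with disrotatory 2π-electrocyclic cleavage of the old C2–C3 fusion bond, which places the carbene carbon between them as C3 of the 3-bromo-4-siloxybenzopyrylium ion 17, and transfer of the silyl group to bromide or tert-butoxide unveils the C4 carbonyl of 18. The closest known reaction types are the dihalocarbene one-carbon ring expansion of cyclic silyl enol ethers to α-halo enones and the Ciamician–Dennstedt-type halocarbene expansion of indoles and benzofurans; their merger on a 3-siloxybenzofuran to deliver a chromone is not documented. The six-membered pyranone ring arises by ring expansion and not by cyclisation: both new bonds (flavone C2–C3 and C3–C4) are made in the cyclopropanation and the ring grows when the internal cyclopropane bond opens. No stereocentre is created in 18; 16 is a racemic, necessarily cis-fused intermediate whose two stereocentres are erased on opening. The step needs chemoselective addition to the furan double bond and cleavage of the internal rather than an outer cyclopropane bond: the doubly oxygenated tetrasubstituted C2=C3 bond is the most nucleophilic π bond in 14 (ring A is fully substituted and anisole rings are poor carbene acceptors), the forming allyl cation is stabilised at one terminus by O1 and the anisyl group and at the other by the siloxy oxygen, and the bulky TBS group in a non-polar medium at low temperature should keep the silyl ether intact until ionisation has occurred. The bromine that stays on C3 is the handle for the hydroxyl group.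

Step 9
Reactants: 18 3-bromo-5,6,7-trimethoxy-8-(methoxymethoxy)-2-(4-methoxyphenyl)-4H-chromen-4-one
Product: 21 3-hydroxy-5,6,7-trimethoxy-8-(methoxymethoxy)-2-(4-methoxyphenyl)-4H-chromen-4-one, via chromon-3-ylmagnesium chloride 19 (not isolated), via dimethyl chromon-3-ylboronate 20 (not isolated)
Conditions: iPrMgCl·LiCl, THF, −40 °C; B(OMe)3, −40 → 0 °C; AcOH, 30% H2O2, 0 °C
Reagents that add atoms: hydrogen peroxide, OO (the C3 oxygen); isopropylmagnesium chloride, CC(C)[Mg]Cl (MgCl of 19 only); trimethyl borate, COB(OC)OC (boron group of 20 only)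
Why: Bromine–magnesium exchange on the α-bromo vinylogous ester, borylation and boronate oxidation under acidic peroxide (the analogous 3-lithioflavones are known to persist at low temperature and to give flavonols this way), which avoids the alkaline peroxide that degrades flavonols.

Step 10
Reactants: 21 3-hydroxy-5,6,7-trimethoxy-8-(methoxymethoxy)-2-(4-methoxyphenyl)-4H-chromen-4-one
Product: 22 3,8-dihydroxy-5,6,7-trimethoxy-2-(4-methoxyphenyl)-4H-chromen-4-one
Conditions: 3 M HCl, MeOH, 45 °C
Reagents that add atoms: none
Why: Acid-catalysed acetal cleavage (MOM removal by transacetalisation to methanol); the aryl methyl ethers, including the peri 5-OMe, and the flavonol should be stable to dilute protic acid.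

**Compound list**

1 | 2,3,4-trimethoxybenzaldehyde | COc1ccc(C=O)c(OC)c1OC | starting material
2 | 2,3,4-trimethoxyphenyl formate | O=COc1ccc(OC)c(OC)c1OC | intermediate (not isolated)
3 | 2,3,4-trimethoxyphenol | Oc1ccc(OC)c(OC)c1OC | intermediate
4 | 1,2,3-trimethoxy-4-(methoxymethoxy)benzene | COCOc1ccc(OC)c(OC)c1OC | intermediate
5 | [3,4,5-trimethoxy-2-(methoxymethoxy)phenyl]lithium | [Li]c1cc(OC)c(OC)c(OC)c1OCOC | intermediate (not isolated)
6 | dimethyl [3,4,5-trimethoxy-2-(methoxymethoxy)phenyl]boronate | COB(OC)c1cc(OC)c(OC)c(OC)c1OCOC | intermediate (not isolated)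
7 | 3,4,5-trimethoxy-2-(methoxymethoxy)phenol | Oc1cc(OC)c(OC)c(OC)c1OCOC | intermediate
8 | 2-iodo-3,4,5-trimethoxy-6-(methoxymethoxy)phenol | Oc1c(I)c(OC)c(OC)c(OC)c1OCOC | intermediate
9 | methyl (4-methoxyphenyl)acetate | COC(=O)Cc1ccc(OC)cc1 | starting material
10 | methyl bromo(4-methoxyphenyl)acetate (racemic) | COC(=O)C(Br)c1ccc(OC)cc1 | intermediate
11 | methyl [2-iodo-3,4,5-trimethoxy-6-(methoxymethoxy)phenoxy](4-methoxyphenyl)acetate (racemic) | COC(=O)C(Oc1c(I)c(OC)c(OC)c(OC)c1OCOC)c1ccc(OC)cc1 | intermediate
12 | the aryllithium of 11, lithium in place of iodine (racemic) | COC(=O)C(Oc1c([Li])c(OC)c(OC)c(OC)c1OCOC)c1ccc(OC)cc1 | intermediate (not isolated)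
13 | lithium 4,5,6-trimethoxy-7-(methoxymethoxy)-2-(4-methoxyphenyl)-1-benzofuran-3-olate | [Li]Oc1c(-c2ccc(OC)cc2)oc2c(OCOC)c(OC)c(OC)c(OC)c12 | intermediate (not isolated)
14 | tert-butyl{[4,5,6-trimethoxy-7-(methoxymethoxy)-2-(4-methoxyphenyl)-1-benzofuran-3-yl]oxy}dimethylsilane | COCOc1c(OC)c(OC)c(OC)c2c(O[Si](C)(C)C(C)(C)C)c(-c3ccc(OC)cc3)oc12 | intermediate
15 | bromoform | BrC(Br)Br | starting material
16 | tert-butyl{[1,1-dibromo-4,5,6-trimethoxy-3-(methoxymethoxy)-1a-(4-methoxyphenyl)-1,1a-dihydro-6bH-cyclopropa[b][1]benzofuran-6b-yl]oxy}dimethylsilane (racemic, cis-fused) | COCOc1c(OC)c(OC)c(OC)c2c1OC1(c3ccc(OC)cc3)C(Br)(Br)C21O[Si](C)(C)C(C)(C)C | intermediate (not isolated)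
17 | 3-bromo-4-[(tert-butyldimethylsilyl)oxy]-5,6,7-trimethoxy-8-(methoxymethoxy)-2-(4-methoxyphenyl)chromenylium bromide | COCOc1c(OC)c(OC)c(OC)c2c(O[Si](C)(C)C(C)(C)C)c(Br)c(-c3ccc(OC)cc3)[o+]c12.[Br-] | intermediate (not isolated)
18 | 3-bromo-5,6,7-trimethoxy-8-(methoxymethoxy)-2-(4-methoxyphenyl)-4H-chromen-4-one | COCOc1c(OC)c(OC)c(OC)c2c(=O)c(Br)c(-c3ccc(OC)cc3)oc12 | intermediate
19 | [5,6,7-trimethoxy-8-(methoxymethoxy)-2-(4-methoxyphenyl)-4-oxo-4H-chromen-3-yl]magnesium chloride | COCOc1c(OC)c(OC)c(OC)c2c(=O)c([Mg]Cl)c(-c3ccc(OC)cc3)oc12 | intermediate (not isolated)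
20 | dimethyl [5,6,7-trimethoxy-8-(methoxymethoxy)-2-(4-methoxyphenyl)-4-oxo-4H-chromen-3-yl]boronate | COCOc1c(OC)c(OC)c(OC)c2c(=O)c(B(OC)OC)c(-c3ccc(OC)cc3)oc12 | intermediate (not isolated)
21 | 3-hydroxy-5,6,7-trimethoxy-8-(methoxymethoxy)-2-(4-methoxyphenyl)-4H-chromen-4-one | COCOc1c(OC)c(OC)c(OC)c2c(=O)c(O)c(-c3ccc(OC)cc3)oc12 | intermediate
22 | 3,8-dihydroxy-5,6,7-trimethoxy-2-(4-methoxyphenyl)-4H-chromen-4-one (achiral) | COc1ccc(-c2oc3c(O)c(OC)c(OC)c(OC)c3c(=O)c2O)cc1 | target

**Step count**

Total: 10 steps. Longest linear sequence: 9 steps (steps 1–4 and 6–10, from 2,3,4-trimethoxybenzaldehyde); step 5 is a one-step side branch.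

**Steps most likely to fail**

Step 8 (proposed new method). The carbene may add too slowly to the crowded, tetrasubstituted furan double bond and be lost to self-decay. Attack of tert-butoxide on silicon before ionisation would open the cyclopropanolate at an outer bond (C-dibromomethylation, as in the abnormal Reimer–Tiemann reaction) instead of at the fusion bond. Excess base could also induce ring contraction of the bromochromone. The fallback uses known chemistry, sets out from 8 and returns at 21, closing the pyranone by cyclisation instead of ring expansion. Palladium-catalysed carbonylative Sonogashira annulation of 8 with 4-ethynylanisole (PdCl2(dppf), Et2NH, CO) should give 5,6,7-trimethoxy-8-(methoxymethoxy)-2-(4-methoxyphenyl)-4H-chromen-4-one F1. Epoxidation of its C2=C3 bond with dimethyldioxirane (acetone–CH2Cl2, 0 °C) should give the 2,3-epoxyflavanone F2, which is expected to isomerise to the flavonol 21 on silica gel or with a trace of p-TsOH.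

Step 7. Proton transfer from the acidic α-C–H of the ester to the aryllithium, or deprotonation or ester attack by tert-butyllithium in competition with the exchange, would return deiodinated or over-added material; O-silylation of the enolate may also be incomplete. The fallback sets out from 11 and returns at 14; it removes the acidic site by using the carboxylate as acyl acceptor. Saponification (LiOH, THF–H2O) should give [2-iodo-3,4,5-trimethoxy-6-(methoxymethoxy)phenoxy](4-methoxyphenyl)acetic acid F3. Parham cyclisation of its lithium salt (n-BuLi, 2.2 equiv, THF, −100 °C → rt), whose dilithio gem-diolate survives until work-up, should give 4,5,6-trimethoxy-7-(methoxymethoxy)-2-(4-methoxyphenyl)-1-benzofuran-3(2H)-one F4. This is handled under argon and O-silylated (TBSOTf, Et3N, CH2Cl2, 0 °C) to 14.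

Step 9. The 3-magnesiated chromone may fragment by β-elimination of the phenoxide (ring opening to an alkynyl ketone), the Grignard reagent may add to C2 or C4 of the pyranone, or the flavonol may be over-oxidised in the peroxide stage. The fallback sets out from 18 and returns at 21; it avoids any polar organometallic. Miyaura borylation (B2pin2, PdCl2(dppf), KOAc, dioxane, 80 °C) should give 5,6,7-trimethoxy-8-(methoxymethoxy)-2-(4-methoxyphenyl)-3-(4,4,5,5-tetramethyl-1,3,2-dioxaborolan-2-yl)-4H-chromen-4-one F5, which is oxidised under near-neutral conditions (NaBO3·4H2O, THF–H2O, rt) to 21.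

**Further compounds**

F1 | step 8 | 5,6,7-trimethoxy-8-(methoxymethoxy)-2-(4-methoxyphenyl)-4H-chromen-4-one | COCOc1c(OC)c(OC)c(OC)c2c(=O)cc(-c3ccc(OC)cc3)oc12
F2 | step 8 | 2,3-epoxy-5,6,7-trimethoxy-8-(methoxymethoxy)-2-(4-methoxyphenyl)-2,3-dihydro-4H-chromen-4-one (racemic) | COCOc1c(OC)c(OC)c(OC)c2c1OC1(c3ccc(OC)cc3)OC1C2=O
F3 | step 7 | [2-iodo-3,4,5-trimethoxy-6-(methoxymethoxy)phenoxy](4-methoxyphenyl)acetic acid (racemic) | OC(=O)C(Oc1c(I)c(OC)c(OC)c(OC)c1OCOC)c1ccc(OC)cc1
F4 | step 7 | 4,5,6-trimethoxy-7-(methoxymethoxy)-2-(4-methoxyphenyl)-1-benzofuran-3(2H)-one (racemic) | COCOc1c(OC)c(OC)c(OC)c2c1OC(c1ccc(OC)cc1)C2=O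
F5 | step 9 | 5,6,7-trimethoxy-8-(methoxymethoxy)-2-(4-methoxyphenyl)-3-(4,4,5,5-tetramethyl-1,3,2-dioxaborolan-2-yl)-4H-chromen-4-one | COCOc1c(OC)c(OC)c(OC)c2c(=O)c(B3OC(C)(C)C(C)(C)O3)c(-c3ccc(OC)cc3)oc12
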